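The data are calculated for substances that don't exist; scatter was added.

I left 3 questions for whoever took over the bench; they stand below with the runs so far.

| flask | starting material | free catalyst | time |
|---|---|---|---|
| red | 0.400 M | 0.0120 M |  |
| teal | 0.800 M | 0.0120 M |  |
| grey | 0.400 M | 0.0180 M |  |
| violet | 0.400 M | 0.0120 M | 45 min |

| red run: time / min | red run: [product] / M | teal run: time / min | teal run: [product] / M | grey run: time / min | grey run: [product] / M |
|---|---|---|---|---|---|
| 2.1 | 0.071 | 2.1 | 0.119 | 2.1 | 0.097 |
| 4.3 | 0.130 | 4.3 | 0.234 | 4.3 | 0.174 |
| 6.4 | 0.190 | 6.4 | 0.319 | 6.4 | 0.233 |
| 8.6 | 0.222 | 8.6 | 0.405 | 8.6 | 0.273 |
| 11 | 0.257 | 11 | 0.469 | 11 | 0.302 |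
| 13 | 0.268 | 13 | 0.513 | 13 | 0.324 |
| 15 | 0.291 | 15 | 0.545 | 15 | 0.323 |

(readings scatter by 0.004 M)

- how the opening rate goes with [free catalyst] round the charge of the red run: the exponent of the rate at two percent of starting material gone to product
- how the opening rate goes with [starting material] round the charge of the red run: the exponent of the rate at two percent of starting material gone to product (one fixed amount of product, the same in the runs compared)
- product in the violet run at 45 min, as a share of the starting material charged

- Overall: starting material -> product, with free catalyst as catalyst.
- Constant volume, constant temperature.
- Readings of a species count what is bound in complexes too.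
- An order is taken over about fifteen percent of the charge, up and down.

The violet flask held starting material and free catalyst at the red charge. Free catalyst is not consumed overall, so I froze it and assumed two pseudo-first-order paths for starting material: catalysed conversion to product and a side loss. Their split then stays fixed through a run. The grey run read 0.324 M at 13 min and 0.323 M at 15 min; two readings that close lie within the scatter and do not show that the run had finished, so I took their mean only as a low estimate of its final share Y of the charge. Its first reading stood at 1.37 times the red one, which I took as the gain in catalysed speed.

Y(grey) = 80.9%

missing share / Y (grey) = 0.236

Dividing the loss rate by a catalysed rate that is slower by that factor gave the red charge its loss ratio ρ, the rate of loss of starting material over the rate of product formation, the inverse of a selectivity factor: 0.323.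

Y(violet) = 1 / (1 + ρ) = 75.6%

A low Y for grey made ρ a high estimate and this share a low one, and I expected it as a low estimate of the product in the violet run at 45 min. The violet catalyst charge was not to be touched, since the question was about the red charge and the grey ratio, at a higher catalyst charge, was lower than the red one.

The forecast gave 0.85, 0.8 and 83%, higher than my share: “Grey flattens at about 0.325–0.335 M, which suggests equilibrium near 83%”.

The flask gave 0.76, 0.70 and 79.9%, and all 3 forecast values held within their margins.

    2 free catalyst ⇌ catalyst dimer, settled at all times (30.10 /M)
    free catalyst + starting material → product + free catalyst (22.74 /M/min)
    starting material → decomposed substrate (0.04614 /min)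
    2 starting material ⇌ idle substrate dimer, settled at all times (2.130 /M)

The violet run fell short of its charge because of the step from starting material to decomposed substrate. Its share gives ρ = 0.251, lower than my 0.323. What would turn the forecast's 83% wrong is that step going. With it taken away ρ is zero, so Y should be the whole charge, and the violet run gave 99.9%.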